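**Strategy.** Ring C is cut at the O1–C8a bond. C8a, C5 and C7 of ring A all carry oxygen, are meta to one another and sit ortho, ortho and para to the C4 carbonyl, so ring A is taken from a symmetric 2,4,6-trifluorobenzoyl unit in which each of these C–O bonds can be made by SNAr. The key step closes ring C by attack of the diketone enolate oxygen on an ortho C–F carbon. Its precursor is a 1-aryl-3-(2,4,6-trifluorophenyl)propane-1,3-dione whose diprenylated ring B phenol is masked as an allyl ether; the two later ring A oxygens also enter as allyl ethers, so one acid-free Pd(PPh3)4 step unmasks all three phenols beside the acid-sensitive ortho-prenyl groups.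

Key step: step 5

Remark: in step 6 the fluorine para to the C4 carbonyl (C7) is taken to be displaced first, the order having no effect on the product; the three allyl ethers in step 7 fall in no defined order, so the partly deallylated flavones are not treated as discrete intermediates.

**Step 1**
Reactants: 1 4-bromophenol; 2 1-bromo-3-methylbut-2-ene (prenyl bromide)
Product: 4 4-bromo-2,6-bis(3-methylbut-2-en-1-yl)phenol, via monoprenyl bromophenol 3 (not isolated)
Conditions: NaH (2.2 equiv), PhMe, 0 °C; then 2 (2.2 equiv), rt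
Reagents that add atoms: 1-bromo-3-methylbut-2-ene (prenyl bromide, the second equivalent of 2), CC(C)=CCBr
Why: In toluene the sodium phenoxide reacts as a tight ion pair, so the first equivalent of prenyl bromide is attacked by the ortho carbon and not by oxygen (phenoxide ortho-C-alkylation), the para position is blocked by bromine, and the mono-prenyl phenol 3 is deprotonated by the second equivalent of NaH and alkylated at the other ortho carbon by the second equivalent of prenyl bromide.

**Step 2**
Reactants: 4 4-bromo-2,6-bis(3-methylbut-2-en-1-yl)phenol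
Product: 5 5-bromo-1,3-bis(3-methylbut-2-en-1-yl)-2-(prop-2-en-1-yloxy)benzene
Conditions: allyl bromide, K2CO3, DMF, rt
Reagents that add atoms: allyl bromide (3-bromoprop-1-ene), C=CCBr
Why: Williamson etherification of the potassium phenoxide in a dipolar aprotic solvent goes at oxygen because both ortho positions and the para position are substituted, and the allyl ether masks the acidic phenol for the organolithium and enolate steps while remaining removable later without acid.

**Step 3**
Reactants: 5 5-bromo-1,3-bis(3-methylbut-2-en-1-yl)-2-(prop-2-en-1-yloxy)benzene; 6 N-methoxy-N-methylacetamide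
Product: 9 1-[3,5-bis(3-methylbut-2-en-1-yl)-4-(prop-2-en-1-yloxy)phenyl]ethan-1-one, via aryllithium 7 (not isolated), via lithium hemiaminal alkoxide 8 (not isolated)
Conditions: n-BuLi, THF, −78 °C; then 6, −78 → 0 °C; then H2O
Reagents that add atoms: none
Why: Bromine–lithium exchange at −78 °C is much faster than any attack of n-BuLi on the allyl ether, and the aryllithium 7 adds only once to the Weinreb amide because the chelated tetrahedral adduct 8 holds until the water quench (Weinreb ketone synthesis).

**Step 4**
Reactants: 9 1-[3,5-bis(3-methylbut-2-en-1-yl)-4-(prop-2-en-1-yloxy)phenyl]ethan-1-one; 10 2,4,6-trifluorobenzoyl chloride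
Product: 12 1-[3,5-bis(3-methylbut-2-en-1-yl)-4-(prop-2-en-1-yloxy)phenyl]-3-(2,4,6-trifluorophenyl)propane-1,3-dione, via lithium enolate 11 (not isolated)
Conditions: LiN(SiMe3)2 (2.2 equiv), THF, −78 °C; then 10, −78 °C; AcOH quench at −78 °C
Reagents that add atoms: none
Why: Crossed Claisen-type C-acylation of the lithium enolate 11 by the acid chloride at −78 °C, in which the second equivalent of base takes up the more acidic diketone as its lithium chelate so that it is not acylated again, and the cold acetic acid quench returns 12 before any ring closure can start.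

**Step 5**
Reactants: 12 1-[3,5-bis(3-methylbut-2-en-1-yl)-4-(prop-2-en-1-yloxy)phenyl]-3-(2,4,6-trifluorophenyl)propane-1,3-dione
Product: 15 2-[3,5-bis(3-methylbut-2-en-1-yl)-4-(prop-2-en-1-yloxy)phenyl]-5,7-difluoro-4H-chromen-4-one, via potassium enolate 13 (not isolated), via Meisenheimer adduct 14 (not isolated)
Conditions: K2CO3 (2 equiv), DMF, 60 °C
Reagents that add atoms: none
Why: K2CO3 converts 12 into the chelated Z-enolate 13, whose oxygen on the future C2 adds to one of the two equivalent ortho C–F carbons of the trifluorobenzoyl ring to give the Meisenheimer adduct 14, in which the charge is taken up by the C4 carbonyl and eased inductively by the two fluorines meta to the attacked carbon, and loss of fluoride then restores the arene (addition–elimination SNAr). The closest known reaction type is the base-mediated cyclisation of 1-(2-fluoroaryl)-1,3-diketones to flavones, the oxygen analogue of the ring closure that builds 4-quinolones. Ring C closes as a six-membered ring at the sp2 carbon C8a, a closure that counts as 6-exo-trig on the C8a=C8 bond and as 6-endo-trig when written as an oxa-Michael addition to the C8a=C4a–C4=O unit, both of which are favoured. No stereocentre is formed. The step needs O-arylation through the C2 oxygen and attack at an ortho and not the para fluorine: C3 and the C4 oxygen could only close four-membered rings, the two ortho fluorines are equivalent, and the six-membered intramolecular path outruns any bimolecular displacement of the para fluorine, so the fluorines at C5 and C7 survive for step 6.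

**Step 6**
Reactants: 15 2-[3,5-bis(3-methylbut-2-en-1-yl)-4-(prop-2-en-1-yloxy)phenyl]-5,7-difluoro-4H-chromen-4-one; 16 prop-2-en-1-ol (allyl alcohol)
Product: 18 2-[3,5-bis(3-methylbut-2-en-1-yl)-4-(prop-2-en-1-yloxy)phenyl]-5,7-bis(prop-2-en-1-yloxy)-4H-chromen-4-one, via 7-allyloxy-5-fluoroflavone 17 (not isolated)
Conditions: NaH (3 equiv), 16 (excess), THF, 0 → 60 °C
Reagents that add atoms: prop-2-en-1-ol (allyl alcohol, the second equivalent of 16), C=CCO
Why: Twofold SNAr by two equivalents of NaOCH2CH=CH2 on aryl fluorides activated para (C7) and ortho (C5) to the C4 carbonyl, in which the C7 ether formed first is meta to C5 and so does not feed electron density to the second site of attack, while the excess free alcohol keeps any addition at C2 reversible.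

**Step 7**
Reactants: 18 2-[3,5-bis(3-methylbut-2-en-1-yl)-4-(prop-2-en-1-yloxy)phenyl]-5,7-bis(prop-2-en-1-yloxy)-4H-chromen-4-one
Product: 19 honyucitrin, 5,7-dihydroxy-2-[4-hydroxy-3,5-bis(3-methylbut-2-en-1-yl)phenyl]-4H-chromen-4-one
Conditions: Pd(PPh3)4 (5 mol %), morpholine (10 equiv), THF, rt
Reagents that add atoms: none
Why: Zerovalent palladium ionises each allyl aryl ether to a π-allyl complex and a phenoxide and morpholine traps the allyl group irreversibly (Tsuji–Trost deallylation), under neutral to basic conditions that should leave the trisubstituted prenyl alkenes and the freed ortho-prenyl phenol untouched.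

**Compound list**

1 | 4-bromophenol | Oc1ccc(Br)cc1 | starting material
2 | 1-bromo-3-methylbut-2-ene (prenyl bromide) | CC(C)=CCBr | starting material
3 | 4-bromo-2-(3-methylbut-2-en-1-yl)phenol | CC(C)=CCc1cc(Br)ccc1O | intermediate (not isolated)
4 | 4-bromo-2,6-bis(3-methylbut-2-en-1-yl)phenol | CC(C)=CCc1cc(Br)cc(CC=C(C)C)c1O | intermediate
5 | 5-bromo-1,3-bis(3-methylbut-2-en-1-yl)-2-(prop-2-en-1-yloxy)benzene | CC(C)=CCc1cc(Br)cc(CC=C(C)C)c1OCC=C | intermediate
6 | N-methoxy-N-methylacetamide | CC(=O)N(C)OC | starting material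
7 | [3,5-bis(3-methylbut-2-en-1-yl)-4-(prop-2-en-1-yloxy)phenyl]lithium | [Li]c1cc(CC=C(C)C)c(OCC=C)c(CC=C(C)C)c1 | intermediate (not isolated)
8 | lithium 1-[3,5-bis(3-methylbut-2-en-1-yl)-4-(prop-2-en-1-yloxy)phenyl]-1-[methoxy(methyl)amino]ethan-1-olate (racemic; centre lost on collapse) | [Li+].[O-]C(C)(N(C)OC)c1cc(CC=C(C)C)c(OCC=C)c(CC=C(C)C)c1 | intermediate (not isolated)
9 | 1-[3,5-bis(3-methylbut-2-en-1-yl)-4-(prop-2-en-1-yloxy)phenyl]ethan-1-one | CC(=O)c1cc(CC=C(C)C)c(OCC=C)c(CC=C(C)C)c1 | intermediate
10 | 2,4,6-trifluorobenzoyl chloride | O=C(Cl)c1c(F)cc(F)cc1F | starting material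
11 | lithium 1-[3,5-bis(3-methylbut-2-en-1-yl)-4-(prop-2-en-1-yloxy)phenyl]ethen-1-olate | [Li+].[O-]C(=C)c1cc(CC=C(C)C)c(OCC=C)c(CC=C(C)C)c1 | intermediate (not isolated)
12 | 1-[3,5-bis(3-methylbut-2-en-1-yl)-4-(prop-2-en-1-yloxy)phenyl]-3-(2,4,6-trifluorophenyl)propane-1,3-dione (drawn as the diketo tautomer) | CC(C)=CCc1cc(C(=O)CC(=O)c2c(F)cc(F)cc2F)cc(CC=C(C)C)c1OCC=C | intermediate (key-step precursor)
13 | potassium (Z)-1-[3,5-bis(3-methylbut-2-en-1-yl)-4-(prop-2-en-1-yloxy)phenyl]-3-oxo-3-(2,4,6-trifluorophenyl)prop-1-en-1-olate | [K+].[O-]/C(=C\C(=O)c1c(F)cc(F)cc1F)c1cc(CC=C(C)C)c(OCC=C)c(CC=C(C)C)c1 | intermediate (not isolated)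
14 | potassium 2-[3,5-bis(3-methylbut-2-en-1-yl)-4-(prop-2-en-1-yloxy)phenyl]-5,7,8a-trifluoro-8aH-chromen-4-olate (Meisenheimer adduct, racemic at C8a; centre lost with fluoride) | [K+].[O-]C1=C2C(F)=CC(F)=CC2(F)OC(=C1)c1cc(CC=C(C)C)c(OCC=C)c(CC=C(C)C)c1 | intermediate (not isolated)
15 | 2-[3,5-bis(3-methylbut-2-en-1-yl)-4-(prop-2-en-1-yloxy)phenyl]-5,7-difluoro-4H-chromen-4-one | CC(C)=CCc1cc(-c2cc(=O)c3c(F)cc(F)cc3o2)cc(CC=C(C)C)c1OCC=C | intermediate (key-step product)
16 | prop-2-en-1-ol (allyl alcohol) | C=CCO | starting material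
17 | 2-[3,5-bis(3-methylbut-2-en-1-yl)-4-(prop-2-en-1-yloxy)phenyl]-5-fluoro-7-(prop-2-en-1-yloxy)-4H-chromen-4-one | CC(C)=CCc1cc(-c2cc(=O)c3c(F)cc(OCC=C)cc3o2)cc(CC=C(C)C)c1OCC=C | intermediate (not isolated)
18 | 2-[3,5-bis(3-methylbut-2-en-1-yl)-4-(prop-2-en-1-yloxy)phenyl]-5,7-bis(prop-2-en-1-yloxy)-4H-chromen-4-one | CC(C)=CCc1cc(-c2cc(=O)c3c(OCC=C)cc(OCC=C)cc3o2)cc(CC=C(C)C)c1OCC=C | intermediate
19 | honyucitrin, 5,7-dihydroxy-2-[4-hydroxy-3,5-bis(3-methylbut-2-en-1-yl)phenyl]-4H-chromen-4-one (no stereocentre, no stereogenic double bond) | CC(C)=CCc1cc(-c2cc(=O)c3c(O)cc(O)cc3o2)cc(CC=C(C)C)c1O | target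

**Step count and risk**

Total step count: 7. Longest linear sequence: 7 steps (1 → 19).

The three steps most likely to fail, in falling order of risk:

Step 6. The second displacement, at C5, may stall once the C7 ether is in place, or the alkoxide may add at C2 and open ring C at the temperature the second displacement needs. The fallback sets out from 15 and comes back to the route at 19. Compound 15 would be treated with one equivalent of NaOCH2CH=CH2 in THF at 0 °C so that the reaction stops at the mono-ether 17, which is then isolated. The remaining C5 fluorine would be replaced by a weakly basic, strongly nucleophilic hydroxide surrogate of the α-effect type. (E)-Benzaldoxime and K2CO3 in DMSO at 60 °C should give the O-aryl oxime 2-[3,5-bis(3-methylbut-2-en-1-yl)-4-(prop-2-en-1-yloxy)phenyl]-5-{[(E)-benzylideneamino]oxy}-7-(prop-2-en-1-yloxy)-4H-chromen-4-one F1. In the same flask this should lose benzonitrile by base-induced elimination and deliver 2-[3,5-bis(3-methylbut-2-en-1-yl)-4-(prop-2-en-1-yloxy)phenyl]-5-hydroxy-7-(prop-2-en-1-yloxy)-4H-chromen-4-one F2. Because this is the last substitution on ring A, the phenoxide it leaves behind deactivates nothing further. The two remaining allyl ethers of F2 would be cleaved with Pd(PPh3)4 and morpholine as in step 7 to give 19.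

Step 1. Alkylation at oxygen and incomplete or excessive alkylation at carbon may erode the supply of the diprenyl phenol. The fallback sets out from 1 and comes back at 4, and builds both side chains by sigmatropic rearrangement followed by olefin metathesis. O-Allylation of 1 (allyl bromide, K2CO3, acetone, reflux) should give 1-bromo-4-(prop-2-en-1-yloxy)benzene F3, and Claisen rearrangement of this ether in N,N-diethylaniline at 190 °C should give 4-bromo-2-(prop-2-en-1-yl)phenol F4. A second O-allylation under the same conditions should give 4-bromo-2-(prop-2-en-1-yl)-1-(prop-2-en-1-yloxy)benzene F5, and a second Claisen rearrangement should give 4-bromo-2,6-bis(prop-2-en-1-yl)phenol F6. Cross-metathesis of F6 with excess 2-methylbut-2-ene and the second-generation Grubbs catalyst in CH2Cl2 at 40 °C should turn both allyl groups into prenyl groups and give 4.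

Step 4. The enolate may be acylated at oxygen to the enol ester, or the product may be acylated a second time. The fallback sets out from 9 and comes back at 12, and replaces the acylation by an aldol addition and an oxidation. The lithium enolate 11 (LiN(SiMe3)2, THF, −78 °C) would be added to 2,4,6-trifluorobenzaldehyde to give racemic 1-[3,5-bis(3-methylbut-2-en-1-yl)-4-(prop-2-en-1-yloxy)phenyl]-3-hydroxy-3-(2,4,6-trifluorophenyl)propan-1-one F7. Dess–Martin periodinane with NaHCO3 in CH2Cl2 at rt should oxidise F7 to the diketone 12 without touching the prenyl or allyl groups.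

**Further compounds**

F1 | step 6 | 2-[3,5-bis(3-methylbut-2-en-1-yl)-4-(prop-2-en-1-yloxy)phenyl]-5-{[(E)-benzylideneamino]oxy}-7-(prop-2-en-1-yloxy)-4H-chromen-4-one (not isolated) | CC(C)=CCc1cc(-c2cc(=O)c3c(O/N=C/c4ccccc4)cc(OCC=C)cc3o2)cc(CC=C(C)C)c1OCC=C
F2 | step 6 | 2-[3,5-bis(3-methylbut-2-en-1-yl)-4-(prop-2-en-1-yloxy)phenyl]-5-hydroxy-7-(prop-2-en-1-yloxy)-4H-chromen-4-one | CC(C)=CCc1cc(-c2cc(=O)c3c(O)cc(OCC=C)cc3o2)cc(CC=C(C)C)c1OCC=C
F3 | step 1 | 1-bromo-4-(prop-2-en-1-yloxy)benzene | C=CCOc1ccc(Br)cc1
F4 | step 1 | 4-bromo-2-(prop-2-en-1-yl)phenol | C=CCc1cc(Br)ccc1O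
F5 | step 1 | 4-bromo-2-(prop-2-en-1-yl)-1-(prop-2-en-1-yloxy)benzene | C=CCOc1ccc(Br)cc1CC=C
F6 | step 1 | 4-bromo-2,6-bis(prop-2-en-1-yl)phenol | C=CCc1cc(Br)cc(CC=C)c1O
F7 | step 4 | 1-[3,5-bis(3-methylbut-2-en-1-yl)-4-(prop-2-en-1-yloxy)phenyl]-3-hydroxy-3-(2,4,6-trifluorophenyl)propan-1-one (racemic) | CC(C)=CCc1cc(C(=O)CC(O)c2c(F)cc(F)cc2F)cc(CC=C(C)C)c1OCC=C
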